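**Retrosynthetic overview**
1. The last operation is hydrogenolysis of six benzyl ethers. Before it, the full skeleton is assembled by making the bond between the arm CH2 and C6 of ring B, the central 2,4-dihydroxybenzoate ring whose C1 bears the ester carbonyl.
2. That bond comes from a nickel-catalysed, zinc-driven decarboxylative coupling of two electrophilic carbons. One is the N-hydroxyphthalimide ester of the left half extended by one carboxyl carbon; the other is the C6 iodide of the right half.
3. Enabling feature: the O–CH(CH3)–CH2 arm on C6 of ring B is an (R)-3-acyloxybutanoic acid minus its carboxyl carbon. The CH2 can therefore be released as a primary radical from a further (R)-3-hydroxybutanoate unit without touching the adjacent stereocentre. C6 also lies ortho to the C1 ester carbonyl, which activates a carbon–iodine bond there for oxidative addition.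
4. The left half is the ring A acid (from methyl orsellinate) plus two allyl (R)-3-hydroxybutanoate units, joined by ester couplings. For the right half, 1,3-bis(benzyloxy)-5-bromobenzene feeds ring C (opening of (R)-propylene oxide, acetoacetylation, asymmetric hydrogenation) and ring B (halogen exchange, formylation, oxidation), and the two are joined by an ester bond.
5. No ring is formed. Rings A, B and C are bought as benzene rings and linked in the order C–B (ester bond), then A–B (key step).

Key step: step 17

Remark: all four stereocentres of the SMILES read as (R). The two centres of the left half come from sodium (R)-3-hydroxybutanoate, the centre of the ring C arm from (R)-propylene oxide, and the remaining hydroxybutanoate centre from the hydrogenation of step 12.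

**Route**

Step 1
Reactants: 1 methyl orsellinate (methyl 2,4-dihydroxy-6-methylbenzoate)
Product: 2 methyl 2,4-bis(benzyloxy)-6-methylbenzoate
Conditions: BnBr (2.5 equiv), K2CO3 (3 equiv), DMF, 60 °C
Reagents that add atoms: benzyl bromide BrCc1ccccc1
Why: Williamson ether synthesis: K2CO3 in warm DMF deprotonates both phenols, including the hydrogen-bonded one at C2, and the phenoxides displace bromide from benzyl bromide while the hindered methyl ester stays intact.

Step 2
Reactants: 2 methyl 2,4-bis(benzyloxy)-6-methylbenzoate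
Product: 3 2,4-bis(benzyloxy)-6-methylbenzoic acid (ring A acid)
Conditions: KOH, DMSO/H2O, 100 °C; then 1 M HCl
Reagents that add atoms: potassium hydroxide [K+].[OH-]
Why: Saponification of a 2,6-disubstituted benzoate is slow but should go to completion with KOH in hot aqueous DMSO, conditions to which benzyl aryl ethers are inert.

Step 3
Reactants: 4 sodium (R)-3-hydroxybutanoate
Product: 5 allyl (R)-3-hydroxybutanoate
Conditions: allyl bromide, DMF, rt
Reagents that add atoms: allyl bromide C=CCBr
Why: SN2 O-alkylation of the carboxylate needs no added base, so the free secondary hydroxyl group is not alkylated and the (R) centre, which takes no part, is kept.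

Step 4
Reactants: 3 2,4-bis(benzyloxy)-6-methylbenzoic acid; 5 allyl (R)-3-hydroxybutanoate
Product: 7 allyl (3R)-3-{[2,4-bis(benzyloxy)-6-methylbenzoyl]oxy}butanoate, via acid chloride 6 (not isolated)
Conditions: 1-chloro-N,N,2-trimethylprop-1-en-1-amine, CH2Cl2, 0 °C to rt; then 5, Et3N, DMAP, CH2Cl2, rt
Reagents that add atoms: none
Why: The chloroenamine turns the hindered acid into its chloride under neutral conditions that spare the benzyl ethers, and the DMAP-catalysed acylation of the secondary alcohol breaks no bond at the stereocentre, so (R) is retained.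

Step 5
Reactants: 7 allyl (3R)-3-{[2,4-bis(benzyloxy)-6-methylbenzoyl]oxy}butanoate
Product: 8 (3R)-3-{[2,4-bis(benzyloxy)-6-methylbenzoyl]oxy}butanoic acid
Conditions: Pd(PPh3)4 (5 mol%), morpholine, THF, rt; then 1 M HCl wash
Reagents that add atoms: none
Why: Tsuji–Trost deallylation: zerovalent palladium ionises only the allyl ester to a pi-allyl complex that morpholine intercepts, which leaves the aryl ester, the benzyl ethers and the stereocentre untouched.

Step 6
Reactants: 8 (3R)-3-{[2,4-bis(benzyloxy)-6-methylbenzoyl]oxy}butanoic acid; 5 allyl (R)-3-hydroxybutanoate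
Product: 9 allyl (3R)-3-{[(3R)-3-{[2,4-bis(benzyloxy)-6-methylbenzoyl]oxy}butanoyl]oxy}butanoate
Conditions: N,N'-diisopropylcarbodiimide (DIC), DMAP (10 mol%), CH2Cl2, 0 °C to rt
Reagents that add atoms: none
Why: Steglich esterification of an unhindered aliphatic acid with a secondary alcohol, run cold with catalytic DMAP to keep beta-elimination of the aroyloxy group slow, with both (R) centres as spectators.

Step 7
Reactants: 9 allyl (3R)-3-{[(3R)-3-{[2,4-bis(benzyloxy)-6-methylbenzoyl]oxy}butanoyl]oxy}butanoate
Product: 10 (3R)-3-{[(3R)-3-{[2,4-bis(benzyloxy)-6-methylbenzoyl]oxy}butanoyl]oxy}butanoic acid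
Conditions: Pd(PPh3)4 (5 mol%), morpholine, THF, rt; then 1 M HCl wash
Reagents that add atoms: none
Why: The same Tsuji–Trost deallylation as in step 5, selective for the only allyl ester among three ester groups.

Step 8
Reactants: 10 (3R)-3-{[(3R)-3-{[2,4-bis(benzyloxy)-6-methylbenzoyl]oxy}butanoyl]oxy}butanoic acid
Product: 11 1,3-dioxoisoindolin-2-yl (3R)-3-{[(3R)-3-{[2,4-bis(benzyloxy)-6-methylbenzoyl]oxy}butanoyl]oxy}butanoate (left fragment)
Conditions: N-hydroxyphthalimide, DIC, DMAP (10 mol%), CH2Cl2, rt
Reagents that add atoms: N-hydroxyphthalimide O=C1c2ccccc2C(=O)N1O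
Why: Carbodiimide coupling with N-hydroxyphthalimide gives the redox-active ester, an activated ester of a class that is stable on the bench and to chromatography.

Step 9
Reactants: 12 5-bromoresorcinol (5-bromobenzene-1,3-diol)
Product: 13 1,3-bis(benzyloxy)-5-bromobenzene
Conditions: BnBr (2.3 equiv), K2CO3 (3 equiv), DMF, rt to 50 °C
Reagents that add atoms: benzyl bromide BrCc1ccccc1
Why: Williamson ether synthesis on both phenols, the aryl bromide being inert to K2CO3 and benzyl bromide.

Step 10
Reactants: 13 1,3-bis(benzyloxy)-5-bromobenzene; 14 (R)-propylene oxide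
Product: 16 (2R)-1-[3,5-bis(benzyloxy)phenyl]propan-2-ol, via aryl Grignard reagent 15 (not isolated)
Conditions: Mg turnings, THF, reflux; then CuI (10 mol%), 14, −30 to 0 °C; then 1 M HCl
Reagents that add atoms: none
Why: Copper-catalysed opening of a terminal epoxide by an aryl Grignard reagent proceeds by SN2 attack at the unsubstituted CH2, so the C–O bond at the stereocentre of 14 is not broken and the alcohol is (R).

Step 11
Reactants: 16 (2R)-1-[3,5-bis(benzyloxy)phenyl]propan-2-ol
Product: 17 (2R)-1-[3,5-bis(benzyloxy)phenyl]propan-2-yl 3-oxobutanoate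
Conditions: 2,2,6-trimethyl-4H-1,3-dioxin-4-one (1.3 equiv), toluene, 110 °C
Reagents that add atoms: 2,2,6-trimethyl-4H-1,3-dioxin-4-one CC1=CC(=O)OC(C)(C)O1
Why: Thermal retro-hetero-Diels–Alder cleavage of the dioxinone releases acetylketene, which the secondary alcohol traps to give the acetoacetate under neutral conditions without touching the stereocentre.

Step 12
Reactants: 17 (2R)-1-[3,5-bis(benzyloxy)phenyl]propan-2-yl 3-oxobutanoate
Product: 18 (2R)-1-[3,5-bis(benzyloxy)phenyl]propan-2-yl (3R)-3-hydroxybutanoate
Conditions: H2 (10 atm), RuCl2[(R)-BINAP] (1 mol%), MeOH/CH2Cl2, 50 °C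
Reagents that add atoms: none
Why: Noyori asymmetric hydrogenation of a beta-keto ester: the chelated ketone is reduced under catalyst control, the (R)-BINAP ligand delivering the (R) alcohol regardless of the remote (R) centre, and this ruthenium catalyst does not cleave benzyl ethers.

Step 13
Reactants: 13 1,3-bis(benzyloxy)-5-bromobenzene
Product: 19 1,3-bis(benzyloxy)-5-iodobenzene
Conditions: NaI (2 equiv), CuI (5 mol%), trans-N,N'-dimethylcyclohexane-1,2-diamine (10 mol%), 1,4-dioxane, 110 °C
Reagents that add atoms: sodium iodide [Na+].[I-]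
Why: Copper-catalysed aromatic Finkelstein reaction, driven by precipitation of NaBr from dioxane, provides the more reactive aryl iodide needed for the nickel chemistry.

Step 14
Reactants: 19 1,3-bis(benzyloxy)-5-iodobenzene
Product: 21 2,4-bis(benzyloxy)-6-iodobenzaldehyde, via iminium chloride 20 (not isolated)
Conditions: POCl3, DMF, 0 to 70 °C; then H2O
Reagents that add atoms: N,N-dimethylformamide CN(C)C=O; water O
Why: Vilsmeier–Haack formylation: the chloroiminium ion should attack one of the two equivalent ring carbons that are para to one benzyloxy group and ortho to the other, the carbon between the two benzyloxy groups being more crowded.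

Step 15
Reactants: 21 2,4-bis(benzyloxy)-6-iodobenzaldehyde
Product: 22 2,4-bis(benzyloxy)-6-iodobenzoic acid (ring B acid)
Conditions: NaClO2, NaH2PO4, 2-methyl-2-butene, t-BuOH/THF/H2O, rt
Reagents that add atoms: sodium chlorite [Na+].[O-]Cl=O
Why: Pinnick oxidation turns the aldehyde into the acid under buffered conditions, 2-methyl-2-butene removing HOCl before it can chlorinate the electron-rich ring.

Step 16
Reactants: 22 2,4-bis(benzyloxy)-6-iodobenzoic acid; 18 (2R)-1-[3,5-bis(benzyloxy)phenyl]propan-2-yl (3R)-3-hydroxybutanoate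
Product: 24 (2R)-1-[3,5-bis(benzyloxy)phenyl]propan-2-yl (3R)-3-{[2,4-bis(benzyloxy)-6-iodobenzoyl]oxy}butanoate (right fragment), via acid chloride 23 (not isolated)
Conditions: 1-chloro-N,N,2-trimethylprop-1-en-1-amine, CH2Cl2, 0 °C to rt; then 18, Et3N, DMAP, CH2Cl2, rt to 40 °C
Reagents that add atoms: none
Why: Neutral acid chloride formation followed by DMAP-catalysed acylation as in step 4, in which the carbon–oxygen bond at the new (R) centre of 18 is not broken and the carbon–iodine bond is inert.

Step 17
Reactants: 11 N-hydroxyphthalimide ester (left fragment); 24 aryl iodide (right fragment)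
Product: 26 hexa-O-benzylhansforester A (the target carrying benzyl ethers on all six phenol oxygens), via primary alkyl radical 25 (not isolated)
Conditions: NiBr2(dme) (15 mol%), 4,4'-di-tert-butyl-2,2'-bipyridine (dtbbpy, 15 mol%), Zn dust (3 equiv), N,N-dimethylacetamide, rt, 11 (1.5 equiv) added slowly
Reagents that add atoms: none
Why: Zerovalent nickel carrying dtbbpy inserts into the carbon–iodine bond at C6 of ring B, which the ortho ester carbonyl at C1 activates; single-electron reduction of 11 by low-valent nickel or zinc breaks the N–O bond, CO2 leaves, and the primary radical 25 is captured by the arylnickel species to give a trivalent aryl(alkyl)nickel complex that forms the CH2–C6 bond by reductive elimination, after which zinc returns nickel to its low-valent state. The closest known reaction type is the nickel-catalysed decarboxylative cross-electrophile coupling of primary alkyl N-hydroxyphthalimide esters with aryl iodides, which also tolerates a heteroatom substituent beta to the radical carbon. No ring is closed. No stereocentre is made: the radical sits on the CH2 next to the O–CH(CH3) centre, no bond at that centre is broken, and so its (R) configuration and the three remote (R) centres are carried over unchanged. The step needs cross-selectivity over aryl–aryl and alkyl–alkyl dimerisation, secured by the different activation modes of the two electrophiles (two-electron oxidative addition for the iodide, one-electron reduction for the ester) and by slow addition of 11, and it needs chemoselectivity, secured because alkyl esters and benzyl aryl ethers are inert to zinc and low-valent nickel at room temperature. Loss of the beta-acyloxy group, the 1,2-acyloxy shift of 25 and hydrogen transfer across the Z-configured ester link should all be slower than radical capture and reductive elimination at this nickel loading.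

Step 18
Reactants: 26 hexa-O-benzylhansforester A
Product: 27 hansforester A
Conditions: H2 (1 atm), 10% Pd/C, EtOAc/EtOH, rt
Reagents that add atoms: none
Why: Catalytic hydrogenolysis cleaves the six benzyl aryl ethers under neutral conditions, whereas the four ester C–O bonds are aliphatic or homobenzylic rather than benzylic and stay, as do the four (R) centres.

**Compound list**
1 | methyl orsellinate | COC(=O)c1c(C)cc(O)cc1O | starting material
2 | methyl 2,4-bis(benzyloxy)-6-methylbenzoate | COC(=O)c1c(C)cc(OCc2ccccc2)cc1OCc3ccccc3 | intermediate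
3 | 2,4-bis(benzyloxy)-6-methylbenzoic acid | Cc1cc(OCc2ccccc2)cc(OCc3ccccc3)c1C(=O)O | intermediate
4 | sodium (R)-3-hydroxybutanoate | O[C@H](C)CC(=O)[O-].[Na+] | starting material
5 | allyl (R)-3-hydroxybutanoate | O[C@H](C)CC(=O)OCC=C | intermediate
6 | 2,4-bis(benzyloxy)-6-methylbenzoyl chloride (not isolated) | Cc1cc(OCc2ccccc2)cc(OCc3ccccc3)c1C(=O)Cl | intermediate
7 | allyl (3R)-3-{[2,4-bis(benzyloxy)-6-methylbenzoyl]oxy}butanoate | Cc1cc(OCc2ccccc2)cc(OCc3ccccc3)c1C(=O)O[C@H](C)CC(=O)OCC=C | intermediate
8 | (3R)-3-{[2,4-bis(benzyloxy)-6-methylbenzoyl]oxy}butanoic acid | Cc1cc(OCc2ccccc2)cc(OCc3ccccc3)c1C(=O)O[C@H](C)CC(=O)O | intermediate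
9 | allyl (3R)-3-{[(3R)-3-{[2,4-bis(benzyloxy)-6-methylbenzoyl]oxy}butanoyl]oxy}butanoate | Cc1cc(OCc2ccccc2)cc(OCc3ccccc3)c1C(=O)O[C@H](C)CC(=O)O[C@H](C)CC(=O)OCC=C | intermediate
10 | (3R)-3-{[(3R)-3-{[2,4-bis(benzyloxy)-6-methylbenzoyl]oxy}butanoyl]oxy}butanoic acid | Cc1cc(OCc2ccccc2)cc(OCc3ccccc3)c1C(=O)O[C@H](C)CC(=O)O[C@H](C)CC(=O)O | intermediate
11 | 1,3-dioxoisoindolin-2-yl ester of 10 (left fragment) | Cc1cc(OCc2ccccc2)cc(OCc3ccccc3)c1C(=O)O[C@H](C)CC(=O)O[C@H](C)CC(=O)ON4C(=O)c5ccccc5C4=O | intermediate
12 | 5-bromoresorcinol | Oc1cc(O)cc(Br)c1 | starting material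
13 | 1,3-bis(benzyloxy)-5-bromobenzene | Brc1cc(OCc2ccccc2)cc(OCc3ccccc3)c1 | intermediate
14 | (R)-propylene oxide | C[C@@H]1CO1 | starting material
15 | [3,5-bis(benzyloxy)phenyl]magnesium bromide (not isolated) | Br[Mg]c1cc(OCc2ccccc2)cc(OCc3ccccc3)c1 | intermediate
16 | (2R)-1-[3,5-bis(benzyloxy)phenyl]propan-2-ol | O[C@H](C)Cc1cc(OCc2ccccc2)cc(OCc3ccccc3)c1 | intermediate
17 | (2R)-1-[3,5-bis(benzyloxy)phenyl]propan-2-yl 3-oxobutanoate | CC(=O)CC(=O)O[C@H](C)Cc1cc(OCc2ccccc2)cc(OCc3ccccc3)c1 | intermediate
18 | (2R)-1-[3,5-bis(benzyloxy)phenyl]propan-2-yl (3R)-3-hydroxybutanoate | O[C@H](C)CC(=O)O[C@H](C)Cc1cc(OCc2ccccc2)cc(OCc3ccccc3)c1 | intermediate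
19 | 1,3-bis(benzyloxy)-5-iodobenzene | Ic1cc(OCc2ccccc2)cc(OCc3ccccc3)c1 | intermediate
20 | N-[2,4-bis(benzyloxy)-6-iodobenzylidene]-N-methylmethanaminium chloride (not isolated) | C[N+](C)=Cc1c(OCc2ccccc2)cc(OCc3ccccc3)cc1I.[Cl-] | intermediate
21 | 2,4-bis(benzyloxy)-6-iodobenzaldehyde | O=Cc1c(OCc2ccccc2)cc(OCc3ccccc3)cc1I | intermediate
22 | 2,4-bis(benzyloxy)-6-iodobenzoic acid | OC(=O)c1c(OCc2ccccc2)cc(OCc3ccccc3)cc1I | intermediate
23 | 2,4-bis(benzyloxy)-6-iodobenzoyl chloride (not isolated) | ClC(=O)c1c(OCc2ccccc2)cc(OCc3ccccc3)cc1I | intermediate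
24 | (2R)-1-[3,5-bis(benzyloxy)phenyl]propan-2-yl (3R)-3-{[2,4-bis(benzyloxy)-6-iodobenzoyl]oxy}butanoate (right fragment) | Ic1cc(OCc2ccccc2)cc(OCc3ccccc3)c1C(=O)O[C@H](C)CC(=O)O[C@H](C)Cc4cc(OCc5ccccc5)cc(OCc6ccccc6)c4 | intermediate
25 | primary alkyl radical formed from 11 by loss of phthalimide anion and CO2, both centres arranged as in 11 (not isolated) | Cc1cc(OCc2ccccc2)cc(OCc3ccccc3)c1C(=O)O[C@H](C)CC(=O)O[C@H](C)[CH2] | intermediate
26 | hexa-O-benzylhansforester A, all four centres (R) | Cc1cc(OCc2ccccc2)cc(OCc3ccccc3)c1C(=O)O[C@H](C)CC(=O)O[C@H](C)Cc4cc(OCc5ccccc5)cc(OCc6ccccc6)c4C(=O)O[C@H](C)CC(=O)O[C@H](C)Cc7cc(OCc8ccccc8)cc(OCc9ccccc9)c7 | intermediate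
27 | hansforester A | Cc1cc(O)cc(O)c1C(=O)O[C@H](C)CC(=O)O[C@H](C)Cc1cc(O)cc(O)c1C(=O)O[C@H](C)CC(=O)O[C@H](C)Cc1cc(O)cc(O)c1 | target

**Step count**
Total step count: 18.
Longest linear sequence: 9 steps (steps 1, 2, 4, 5, 6, 7, 8, 17, 18).

**Steps most likely to fail**

Step 17.
- **Risk:** The alkyl radical may be consumed by hydrogen abstraction or dimerisation faster than the crowded arylnickel species captures it. The iodide may be reduced to the arene. The beta-acyloxy group may be expelled from an alkylnickel species.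
- **Fallback** (sets out from 8 and 16, comes back at 26): the arm–ring bond is taken from the epoxide opening of step 10, and the C1 carboxyl carbon of ring B is added afterwards. Steglich esterification of 16 with 8 (DIC, DMAP, CH2Cl2, 0 °C) should give (2R)-1-[3,5-bis(benzyloxy)phenyl]propan-2-yl (3R)-3-{[2,4-bis(benzyloxy)-6-methylbenzoyl]oxy}butanoate F1. Vilsmeier–Haack formylation (POCl3, DMF) should select the ester-free, more electron-rich ring, at the carbon ortho to the arm and para to a benzyloxy group. It passes through N-{2,4-bis(benzyloxy)-6-[(2R)-2-{[(3R)-3-{[2,4-bis(benzyloxy)-6-methylbenzoyl]oxy}butanoyl]oxy}propyl]benzylidene}-N-methylmethanaminium chloride F2 and gives on hydrolysis (2R)-1-[3,5-bis(benzyloxy)-2-formylphenyl]propan-2-yl (3R)-3-{[2,4-bis(benzyloxy)-6-methylbenzoyl]oxy}butanoate F3. Pinnick oxidation should give 2,4-bis(benzyloxy)-6-[(2R)-2-{[(3R)-3-{[2,4-bis(benzyloxy)-6-methylbenzoyl]oxy}butanoyl]oxy}propyl]benzoic acid F4. The chloroenamine of step 4 converts it into 2,4-bis(benzyloxy)-6-[(2R)-2-{[(3R)-3-{[2,4-bis(benzyloxy)-6-methylbenzoyl]oxy}butanoyl]oxy}propyl]benzoyl chloride F5, which acylates 18 (Et3N, DMAP) to give 26.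

Step 16.
- **Risk:** Acylation of the secondary alcohol by an aroyl chloride flanked by iodine and a benzyloxy group may be very slow. Base-induced elimination of the beta-oxygen substituent to a crotonate, or hydrolysis of the chloride, could then take over.
- **Fallback** (sets out from 17 and 22, comes back at 24): the roles are reversed, so that the hindered carboxylate is the nucleophile and the alcohol carbon the electrophile. Hydrogenation of 17 with RuCl2[(S)-BINAP] should give (2R)-1-[3,5-bis(benzyloxy)phenyl]propan-2-yl (3S)-3-hydroxybutanoate F6. Mitsunobu esterification of this alcohol with 22 (PPh3, DIAD, toluene, 0 °C to rt) proceeds by SN2 displacement with inversion and should give 24 with the (3R) centre.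

Step 14.
- **Risk:** Formylation may occur in part at the carbon between the two benzyloxy groups. The warm POCl3/DMF medium may also strip benzyl groups or cause protodeiodination.
- **Fallback** (sets out from 19, comes back at 22, bypassing 21): the carboxyl carbon is introduced as CO2 onto a site-defined arylmetal. Iodination of 19 (N-iodosuccinimide, catalytic CF3CO2H, MeCN, rt) should give 1,5-bis(benzyloxy)-2,3-diiodobenzene F7. Iodine–magnesium exchange (iPrMgCl·LiCl, THF, −78 °C) should take the iodine flanked by oxygen and iodine, where the carbanion is best stabilised and strain is relieved. This gives [2,4-bis(benzyloxy)-6-iodophenyl]magnesium chloride F8, which is kept cold to prevent aryne formation and quenched with CO2, then 1 M HCl, to give 22.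

**Further compounds**
F1 | step 17 | (2R)-1-[3,5-bis(benzyloxy)phenyl]propan-2-yl (3R)-3-{[2,4-bis(benzyloxy)-6-methylbenzoyl]oxy}butanoate | Cc1cc(OCc2ccccc2)cc(OCc3ccccc3)c1C(=O)O[C@H](C)CC(=O)O[C@H](C)Cc4cc(OCc5ccccc5)cc(OCc6ccccc6)c4
F2 | step 17 | N-{2,4-bis(benzyloxy)-6-[(2R)-2-{[(3R)-3-{[2,4-bis(benzyloxy)-6-methylbenzoyl]oxy}butanoyl]oxy}propyl]benzylidene}-N-methylmethanaminium chloride | Cc1cc(OCc2ccccc2)cc(OCc3ccccc3)c1C(=O)O[C@H](C)CC(=O)O[C@H](C)Cc4cc(OCc5ccccc5)cc(OCc6ccccc6)c4C=[N+](C)C.[Cl-]
F3 | step 17 | (2R)-1-[3,5-bis(benzyloxy)-2-formylphenyl]propan-2-yl (3R)-3-{[2,4-bis(benzyloxy)-6-methylbenzoyl]oxy}butanoate | Cc1cc(OCc2ccccc2)cc(OCc3ccccc3)c1C(=O)O[C@H](C)CC(=O)O[C@H](C)Cc4cc(OCc5ccccc5)cc(OCc6ccccc6)c4C=O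
F4 | step 17 | 2,4-bis(benzyloxy)-6-[(2R)-2-{[(3R)-3-{[2,4-bis(benzyloxy)-6-methylbenzoyl]oxy}butanoyl]oxy}propyl]benzoic acid | Cc1cc(OCc2ccccc2)cc(OCc3ccccc3)c1C(=O)O[C@H](C)CC(=O)O[C@H](C)Cc4cc(OCc5ccccc5)cc(OCc6ccccc6)c4C(=O)O
F5 | step 17 | 2,4-bis(benzyloxy)-6-[(2R)-2-{[(3R)-3-{[2,4-bis(benzyloxy)-6-methylbenzoyl]oxy}butanoyl]oxy}propyl]benzoyl chloride | Cc1cc(OCc2ccccc2)cc(OCc3ccccc3)c1C(=O)O[C@H](C)CC(=O)O[C@H](C)Cc4cc(OCc5ccccc5)cc(OCc6ccccc6)c4C(=O)Cl
F6 | step 16 | (2R)-1-[3,5-bis(benzyloxy)phenyl]propan-2-yl (3S)-3-hydroxybutanoate | O[C@@H](C)CC(=O)O[C@H](C)Cc1cc(OCc2ccccc2)cc(OCc3ccccc3)c1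
F7 | step 14 | 1,5-bis(benzyloxy)-2,3-diiodobenzene | Ic1cc(OCc2ccccc2)cc(OCc3ccccc3)c1I
F8 | step 14 | [2,4-bis(benzyloxy)-6-iodophenyl]magnesium chloride | Cl[Mg]c1c(OCc2ccccc2)cc(OCc3ccccc3)cc1I
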